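The lactone ring (ring B) is opened at C3–C4. C4 is benzylic on the hydroquinone ring (ring A) and ortho to the C1 carboxyl; C3 is bound to the lactone oxygen O2. C3 can therefore arrive as a carboxylic acid carbon: the benzoate of a benzylic phosphonium salt is O-acylated by the complete chiral side chain as its acid chloride, and the ylide carbon (C4) then attacks the new anhydride carbonyl (C3). This one-pot acylation/intramolecular Wittig reaction joins both fragments and closes ring B as the C3=C4 bond of an isocoumarin. Catalyst-controlled hydrogenation of that enol-lactone bond sets C3, and BBr3 unmasks the phenols and the acid.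

Key step: step 6

Assumption: atom numbers are those of the isochroman-1-one core (C1 carbonyl, O2, C3, C4, C4a, C5 to C8, C8a); 1, 5 and 6 are bought; the antipode of the ruthenium–NHC–diamine ligand set that gives 3R is chosen after assignment on a model isocoumarin.

Step 1
Reactants: 1 2,5-dimethoxybenzyl alcohol
Product: 3 4,7-dimethoxyisobenzofuran-1(3H)-one, via dilithio alkoxide 2 (not isolated)
Conditions: n-BuLi (2.3 equiv), TMEDA, Et2O/hexane, 0 °C to rt; CO2, −78 °C to rt; 2 M HCl
Reagents that add atoms: carbon dioxide, O=C=O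
Why: Directed ortho-metalation should take place at the ring position flanked by the lithium alkoxymethyl group and a methoxy group, and carboxylation followed by acid lactonisation of the hydroxy acid gives the phthalide.

Step 2
Reactants: 3 4,7-dimethoxyisobenzofuran-1(3H)-one
Product: 4 (2-carboxy-3,6-dimethoxybenzyl)triphenylphosphonium bromide
Conditions: Ph3P·HBr (1.05 equiv), neat, 160 °C; trituration with Et2O
Reagents that add atoms: triphenylphosphine hydrobromide, [PH+](c1ccccc1)(c1ccccc1)c1ccccc1.[Br-]
Why: The protonated phthalide is opened by triphenylphosphine through nucleophilic displacement at the benzylic CH2–O carbon (alkyl–oxygen cleavage of the lactone), the usual entry to (2-carboxybenzyl)phosphonium salts, helped here by the ortho methoxy group.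

Step 3
Reactants: 5 (R)-hex-5-en-2-ol; 6 4-(benzyloxy)-4-oxobutanoic acid
Product: 7 benzyl (2R)-hex-5-en-2-yl butanedioate
Conditions: DCC (1.1 equiv), DMAP (0.1 equiv), CH2Cl2, 0 °C to rt
Reagents that add atoms: none
Why: Steglich esterification acylates the secondary alcohol on oxygen without breaking its C–O bond, so the (R) centre bought with 5 is carried over unchanged and already wears the succinate of the target.

Step 4
Reactants: 7 benzyl (2R)-hex-5-en-2-yl butanedioate
Product: 9 benzyl (2R)-6-hydroxyhexan-2-yl butanedioate, via B-alkyl-9-BBN adduct 8 (not isolated)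
Conditions: 9-BBN (1.2 equiv), THF, 0 °C to rt; 30% H2O2, aq. NaOAc, 0 °C to rt
Reagents that add atoms: hydrogen peroxide, OO
Why: Anti-Markovnikov hydroboration–oxidation of the terminal alkene with a borane that does not reduce esters, followed by acetate-buffered oxidation that should spare both ester groups, gives the primary alcohol.

Step 5
Reactants: 9 benzyl (2R)-6-hydroxyhexan-2-yl butanedioate
Product: 10 (5R)-5-{[4-(benzyloxy)-4-oxobutanoyl]oxy}hexanoic acid
Conditions: TEMPO (0.2 equiv), PhI(OAc)2 (2.2 equiv), MeCN/H2O 1:1, rt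
Reagents that add atoms: water, O
Why: Oxoammonium (TEMPO) oxidation takes the primary alcohol through the aldehyde hydrate to the acid under near-neutral conditions that leave the benzyl and secondary esters and the non-enolisable carbinol centre alone.

Step 6
Reactants: 10 (5R)-5-{[4-(benzyloxy)-4-oxobutanoyl]oxy}hexanoic acid; 4 (2-carboxy-3,6-dimethoxybenzyl)triphenylphosphonium bromide
Product: 13 benzyl (2R)-5-(5,8-dimethoxy-1-oxo-1H-isochromen-3-yl)pentan-2-yl butanedioate, via acid chloride 11 (not isolated), via mixed anhydride ylide 12 (not isolated)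
Conditions: 10, (COCl)2 (1.2 equiv), DMF (cat.), CH2Cl2, 0 °C to rt, evaporation; then 4, Et3N (3 equiv), toluene, 0 °C, then 110 °C
Reagents that add atoms: none
Why: The carboxylate of 4 is acylated by acid chloride 11 to a mixed anhydride, a second equivalent of Et3N deprotonates the benzylic phosphonium to the semi-stabilised ylide 12, and the ylide carbon (C4) adds to the aliphatic anhydride carbonyl (C3) to give an oxaphosphetane that collapses to Ph3P=O and the C3=C4 bond. The closest known reaction type is the Wittig olefination of acyl derivatives in its intramolecular form, as used to make 3-substituted isocoumarins from (2-carboxybenzyl)phosphonium salts and acid chlorides. Ring B closes by a 6-exo-trig addition of C4 to the C3 carbonyl followed by cycloreversion, so that C3=C4 ends inside the six-membered ring. No stereocentre is formed, and the (R) carbinol centre of the side chain is non-enolisable and four bonds from the reacting carbonyl, so it should pass unchanged. The step needs O-acylation ahead of ylide C-acylation and attack at the anhydride carbonyl instead of the succinate esters: adding the acid chloride to the carboxylate at 0 °C before heating should secure the first, and only the anhydride carbonyl lies within reach of C4 in a six-membered transition state while being far more electrophilic than an ester.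

Step 7
Reactants: 13 benzyl (2R)-5-(5,8-dimethoxy-1-oxo-1H-isochromen-3-yl)pentan-2-yl butanedioate
Product: 14 benzyl (2R)-5-[(3R)-5,8-dimethoxy-1-oxo-3,4-dihydro-1H-isochromen-3-yl]pentan-2-yl butanedioate
Conditions: ruthenium–NHC–diamine complex from Ru(cod)(2-methylallyl)2, SINpEt·HBF4/KOtBu and 1,2-diphenylethylenediamine (2 mol%), NaOtBu (10 mol%), H2 (50 bar), toluene, 25 °C
Reagents that add atoms: none
Why: Enantioselective homogeneous hydrogenation of the enol-lactone C3=C4 bond of 3-substituted isocoumarins is a known reaction of chiral ruthenium–NHC–diamine catalysts, and the catalyst alone should choose the face that gives 3R because the side-chain centre is too remote to bias it, while benzyl ester, aryl ethers and arene are not reduced under these conditions.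

Step 8
Reactants: 14 benzyl (2R)-5-[(3R)-5,8-dimethoxy-1-oxo-3,4-dihydro-1H-isochromen-3-yl]pentan-2-yl butanedioate
Product: 15 4-{[(2R)-5-[(3R)-5,8-dihydroxy-1-oxo-3,4-dihydro-1H-isochromen-3-yl]pentan-2-yl]oxy}-4-oxobutanoic acid
Conditions: BBr3 (8 equiv), CH2Cl2, −78 °C to 0 °C; then ice-water with aq. Na2S2O4, under argon
Reagents that add atoms: none
Why: Lewis-acid ether and ester cleavage with BBr3 proceeds by bromide attack at unhindered methyl and benzylic carbons, so both aryl methyl ethers and the benzyl ester should fall while the secondary-alkyl succinate and the lactone C3–O bond, which would need substitution at a secondary carbon, should survive with both stereocentres intact.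

Compound list
1 | 2,5-dimethoxybenzyl alcohol | COc1ccc(OC)c(CO)c1 | starting material
2 | lithium (2-lithio-3,6-dimethoxyphenyl)methanolate (dilithio alkoxide) | [Li]OCc1c([Li])c(OC)ccc1OC | intermediate
3 | 4,7-dimethoxyisobenzofuran-1(3H)-one | COc1ccc(OC)c2c1COC2=O | intermediate
4 | (2-carboxy-3,6-dimethoxybenzyl)triphenylphosphonium bromide | COc1ccc(OC)c(C[P+](c2ccccc2)(c2ccccc2)c2ccccc2)c1C(=O)O.[Br-] | intermediate
5 | (R)-hex-5-en-2-ol | C[C@H](CCC=C)O | starting material
6 | 4-(benzyloxy)-4-oxobutanoic acid (monobenzyl succinate) | OC(=O)CCC(=O)OCc1ccccc1 | starting material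
7 | benzyl (2R)-hex-5-en-2-yl butanedioate | C[C@H](CCC=C)OC(=O)CCC(=O)OCc1ccccc1 | intermediate
8 | benzyl (2R)-6-(9-borabicyclo[3.3.1]nonan-9-yl)hexan-2-yl butanedioate (B-alkyl-9-BBN adduct) | C[C@H](CCCCB1C2CCCC1CCC2)OC(=O)CCC(=O)OCc1ccccc1 | intermediate
9 | benzyl (2R)-6-hydroxyhexan-2-yl butanedioate | C[C@H](CCCCO)OC(=O)CCC(=O)OCc1ccccc1 | intermediate
10 | (5R)-5-{[4-(benzyloxy)-4-oxobutanoyl]oxy}hexanoic acid | C[C@H](CCCC(=O)O)OC(=O)CCC(=O)OCc1ccccc1 | intermediate
11 | (5R)-5-{[4-(benzyloxy)-4-oxobutanoyl]oxy}hexanoyl chloride | C[C@H](CCCC(=O)Cl)OC(=O)CCC(=O)OCc1ccccc1 | intermediate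
12 | mixed anhydride of 10 with 3,6-dimethoxy-2-[(triphenylphosphoranylidene)methyl]benzoic acid (mixed anhydride ylide) | COc1ccc(OC)c(C=P(c2ccccc2)(c2ccccc2)c2ccccc2)c1C(=O)OC(=O)CCC[C@@H](C)OC(=O)CCC(=O)OCc1ccccc1 | intermediate
13 | benzyl (2R)-5-(5,8-dimethoxy-1-oxo-1H-isochromen-3-yl)pentan-2-yl butanedioate | C[C@H](CCCC1=Cc2c(OC)ccc(OC)c2C(=O)O1)OC(=O)CCC(=O)OCc1ccccc1 | intermediate
14 | benzyl (2R)-5-[(3R)-5,8-dimethoxy-1-oxo-3,4-dihydro-1H-isochromen-3-yl]pentan-2-yl butanedioate | C[C@H](CCC[C@@H]1Cc2c(OC)ccc(OC)c2C(=O)O1)OC(=O)CCC(=O)OCc1ccccc1 | intermediate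
15 | 4-{[(2R)-5-[(3R)-5,8-dihydroxy-1-oxo-3,4-dihydro-1H-isochromen-3-yl]pentan-2-yl]oxy}-4-oxobutanoic acid | C[C@H](CCC[C@@H]1Cc2c(O)ccc(O)c2C(=O)O1)OC(=O)CCC(=O)O | target

Total step count: 8
Longest linear sequence: 6 steps (steps 3, 4, 5, 6, 7 and 8, from 5)

Steps most likely to fail

Step 6. The ylide may be acylated on carbon, or the aliphatic acid chloride may be drained into ketene by Et3N, before ring closure at the doubly ortho-substituted centre. The fallback closes ring B at the same C3=C4 bond by ring-closing olefin metathesis and sets out from 4 and 9. Wittig reaction of 4 with aqueous formaldehyde (NaOH, H2O, rt) should give 3,6-dimethoxy-2-vinylbenzoic acid F1. Oxidation of 9 with Dess–Martin periodinane (CH2Cl2, rt) gives benzyl (2R)-6-oxohexan-2-yl butanedioate F2, which lithiated trimethylsilyldiazomethane (THF, −78 °C to rt, Colvin rearrangement) should homologate to benzyl (2R)-hept-6-yn-2-yl butanedioate F3. Markovnikov addition of F1 to F3 ([RuCl2(p-cymene)]2, P(2-furyl)3, Na2CO3, toluene, 50 °C) gives (6R)-6-{[4-(benzyloxy)-4-oxobutanoyl]oxy}hept-1-en-2-yl 3,6-dimethoxy-2-vinylbenzoate F4. Second-generation Hoveyda–Grubbs catalyst (toluene, 80 °C) then closes the ring with loss of ethene and comes back to the route at 13.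

Step 7. Face selection may be insufficient, or the catalytic alkoxide may transesterify or open the ester groups. The fallback sets C3 by ketone reduction on the ring-opened lactone and sets out from 13. KOH (aq. EtOH, rt) opens the enol lactone and cleaves both succinate ester bonds to 2-[(6R)-6-hydroxy-2-oxoheptyl]-3,6-dimethoxybenzoic acid F5. An (R)-selective NADPH-dependent ketoreductase (glucose/glucose dehydrogenase recycling, pH 7 buffer, 30 °C) should reduce the ketone to 2-[(2R,6R)-2,6-dihydroxyheptyl]-3,6-dimethoxybenzoic acid F6. TsOH (cat., toluene, rt) lactonises it to (3R)-3-[(4R)-4-hydroxypentyl]-5,8-dimethoxy-3,4-dihydro-1H-isochromen-1-one F7. Esterification of F7 with 6 (DCC, DMAP, CH2Cl2) comes back to the route at 14.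

Step 8. The Lewis acid may also cleave the secondary succinate or the lactone C–O bond, or the benzyl fragment may alkylate ring A. The fallback splits the deprotection into an oxidative and a reductive operation and sets out from 14. (NH4)2Ce(NO3)6 (MeCN/H2O, 0 °C) should demethylate oxidatively to the quinone benzyl (2R)-5-[(3R)-1,5,8-trioxo-3,4,5,8-tetrahydro-1H-isochromen-3-yl]pentan-2-yl butanedioate F8. H2 over Pd/C (10% palladium on carbon, EtOAc, rt) then reduces the quinone to the hydroquinone and hydrogenolyses the benzyl ester in one operation, coming back to the route at 15.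

Further compounds
F1 | step 6 | 3,6-dimethoxy-2-vinylbenzoic acid | COc1ccc(OC)c(C=C)c1C(=O)O
F2 | step 6 | benzyl (2R)-6-oxohexan-2-yl butanedioate | C[C@H](CCCC=O)OC(=O)CCC(=O)OCc1ccccc1
F3 | step 6 | benzyl (2R)-hept-6-yn-2-yl butanedioate | C[C@H](CCCC#C)OC(=O)CCC(=O)OCc1ccccc1
F4 | step 6 | (6R)-6-{[4-(benzyloxy)-4-oxobutanoyl]oxy}hept-1-en-2-yl 3,6-dimethoxy-2-vinylbenzoate | C=C(CCC[C@@H](C)OC(=O)CCC(=O)OCc1ccccc1)OC(=O)c1c(OC)ccc(OC)c1C=C
F5 | step 7 | 2-[(6R)-6-hydroxy-2-oxoheptyl]-3,6-dimethoxybenzoic acid | C[C@H](CCCC(=O)Cc1c(OC)ccc(OC)c1C(=O)O)O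
F6 | step 7 | 2-[(2R,6R)-2,6-dihydroxyheptyl]-3,6-dimethoxybenzoic acid | C[C@H](CCC[C@@H](O)Cc1c(OC)ccc(OC)c1C(=O)O)O
F7 | step 7 | (3R)-3-[(4R)-4-hydroxypentyl]-5,8-dimethoxy-3,4-dihydro-1H-isochromen-1-one | C[C@H](CCC[C@@H]1Cc2c(OC)ccc(OC)c2C(=O)O1)O
F8 | step 8 | benzyl (2R)-5-[(3R)-1,5,8-trioxo-3,4,5,8-tetrahydro-1H-isochromen-3-yl]pentan-2-yl butanedioate | C[C@H](CCC[C@@H]1CC2=C(C(=O)O1)C(=O)C=CC2=O)OC(=O)CCC(=O)OCc1ccccc1
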